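**Assumptions.** Operations run in one pot without isolation count as one step. Compound 6, the ethyl ester of the L‑glutamic acid diazotisation lactone, is taken as purchasable.

**Numbering.** C1 is the benzylic CH2, the terpenoid chain runs to C15 (the CBrMe2 carbon), and the ring carbons are C2–C7. The target is (2R,6S,7S,10S,11S,14S). Both the oxirane and the all‑equatorial cyclohexane correspond to an all‑E polyene precursor.

## Retrosynthetic overview
1. Bromophycolide S comes from aryl ester cleavage and late epoxidation of C10=C11, the only trisubstituted alkene left in a 15‑membered bromo‑macrolide.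
2. The key disconnection is C2–C7 with C6–Br: an anodic, bromide‑mediated transannular bromonium cyclisation of a 19‑membered (2E,6E,10E)‑triene macrolactone.
3. The C14–O acyl bond comes from macrolactonisation of a (14S)‑14‑hydroxy‑15‑bromo seco‑acid, made from the (14S)‑14,15‑diol through the epoxide with retention.
4. C9–C10 comes from a B‑alkyl Suzuki union of a west trienyl benzoate (methylparaben + geranyl bromide) with an east (E)‑vinyl iodide diol. The diol derives from the L‑glutamic acid lactone ester, which supplies the only purchased stereocentre (C14).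
5. Ring order: 19‑membered lactone, then cyclohexane (19 → 15 + 6), then oxirane.

## Route

**Step 1**
Reactants: 1 methyl 4‑hydroxybenzoate; 2 geranyl bromide
Product: 3 methyl 3‑[(2E)‑3,7‑dimethylocta‑2,6‑dienyl]‑4‑hydroxybenzoate
Conditions: NaH (1.0 equiv), toluene, 0 °C → rt; then 2 (0.9 equiv), rt, 24 h
Reagents that add atoms: none
Why: Ortho C‑allylation of a tight sodium phenoxide ion pair in a non‑polar solvent, with the para position blocked and SN2 at the primary allylic carbon keeping the E‑alkene; the yield is modest but the materials are commodities.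

**Step 2**
Reactants: 3
Product: 4 methyl 3‑[(2E,6E)‑3,7‑dimethyl‑8‑oxoocta‑2,6‑dienyl]‑4‑hydroxybenzoate
Conditions: SeO2 (0.3 equiv), t‑BuOOH, salicylic acid (cat.), CH2Cl2, 0 °C → rt; crude, then MnO2, CH2Cl2, rt
Reagents that add atoms: selenium dioxide O=[Se]=O; tert‑butyl hydroperoxide CC(C)(C)OO (oxygen source)
Why: SeO2/TBHP allylic oxidation (ene/[2,3]) picks the E‑methyl of the terminal, least hindered trisubstituted alkene, and MnO2 converges the alcohol/aldehyde mixture to the (E)‑enal.

**Step 3**
Reactants: 4
Product: 5 methyl 3‑[(2E,6E)‑3,7‑dimethylnona‑2,6,8‑trienyl]‑4‑hydroxybenzoate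
Conditions: Ph3PCH3Br (3.0 equiv), KHMDS (2.9 equiv), THF, −78 → 0 °C
Reagents that add atoms: methyltriphenylphosphonium bromide C[P+](c1ccccc1)(c1ccccc1)c1ccccc1.[Br-]
Why: Wittig methylenation of the enal, in which one extra equivalent of ylide absorbs the phenol proton and the benzoate ester is inert at this temperature.

**Step 4**
Reactants: 6 ethyl (2S)‑5‑oxotetrahydrofuran‑2‑carboxylate
Product: 7 (5S)‑5‑(2‑hydroxypropan‑2‑yl)dihydrofuran‑2(3H)‑one
Conditions: MeMgBr (2.1 equiv), THF, −78 → −40 °C; aq NH4Cl
Reagents that add atoms: methylmagnesium bromide C[Mg]Br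
Why: Double Grignard addition to the α‑alkoxy‑activated, chelating exocyclic ester outruns attack on the lactone at low temperature; the stereocentre (future C14) is untouched, and any acyl‑migrated δ‑lactone converges in Step 5.

**Step 5**
Reactants: 7
Product: 8 (3S)‑2‑methylhept‑6‑yne‑2,3‑diol
Conditions: DIBAL‑H (2.2 equiv), CH2Cl2, −78 °C; then MeOH, K2CO3, Ohira–Bestmann reagent, → rt (one pot)
Reagents that add atoms: dimethyl (1‑diazo‑2‑oxopropyl)phosphonate COP(=O)(OC)C(=[N+]=[N-])C(C)=O
Why: Half‑reduction to the lactol, then Seyferth–Gilbert/Ohira–Bestmann homologation of its open hydroxy‑aldehyde form, gives the alkyne diol without protecting groups.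

**Step 6**
Reactants: 8
Product: 9 (3S,6E)‑7‑iodo‑2,6‑dimethylhept‑6‑ene‑2,3‑diol
Conditions: Me3Al (4.5 equiv), Cp2ZrCl2 (0.3 equiv), CH2Cl2, 0 °C → rt; then I2, THF, −30 °C
Reagents that add atoms: trimethylaluminium C[Al](C)C; iodine II
Why: Negishi Zr‑catalysed syn‑carboalumination behaves as for 4‑pentyn‑1‑ol, with the OH groups masked in situ as Al alkoxides, and stereoretentive iodinolysis fixes the E‑trisubstituted C10=C11 geometry.

**Step 7**
Reactants: 5; 9
Product: 10 methyl 3‑[(2E,6E,10E,14S)‑14,15‑dihydroxy‑3,7,11,15‑tetramethylhexadeca‑2,6,10‑trienyl]‑4‑hydroxybenzoate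
Conditions: 5, 9‑BBN (2.2 equiv), THF, 0 °C → rt; then H2O, 9, Pd(dppf)Cl2 (5 mol %), AsPh3, Cs2CO3, DMF, rt
Reagents that add atoms: none (9‑BBN contributes only H)
Why: 9‑BBN hydroborates only the monosubstituted terminus of the diene, and the B‑alkyl Suzuki–Miyaura coupling forms C9–C10 with retention of the vinyl iodide geometry while tolerating the free OH groups.

**Step 8**
Reactants: 10
Product: 11 methyl 3‑{(2E,6E,10E)‑13‑[(2S)‑3,3‑dimethyloxiran‑2‑yl]‑3,7,11‑trimethyltrideca‑2,6,10‑trienyl}‑4‑hydroxybenzoate
Conditions: MeC(OMe)3, PPTS (cat.), CH2Cl2, evaporate; AcBr, CH2Cl2, 0 °C, evaporate; K2CO3, MeOH, rt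
Reagents that add atoms: none
Why: Kolb–Sharpless diol‑to‑epoxide sequence (orthoacetate, acetoxonium, bromoacetate, closure) puts a double inversion on whichever carbon bromide attacks, so C14 stays S; the phenol is untouched, since any adventitious aryl acetate is removed by the K2CO3/MeOH.

**Step 9**
Reactants: 11
Product: 12 3‑{(2E,6E,10E)‑13‑[(2S)‑3,3‑dimethyloxiran‑2‑yl]‑3,7,11‑trimethyltrideca‑2,6,10‑trienyl}‑4‑(pivaloyloxy)benzoic acid
Conditions: LiOH, THF/MeOH/H2O, 50 °C; strip MeOH; PivCl, THF/H2O (pH ≈ 10), 0 °C; citric acid to pH 4–5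
Reagents that add atoms: lithium hydroxide [Li+].[OH-]; pivaloyl chloride CC(C)(C)C(=O)Cl
Why: Saponification (the trisubstituted epoxide is base‑stable) is followed by Schotten–Baumann acylation of the phenoxide, with the mixed anhydride hydrolysing back in the basic medium, to install a DMAP‑resistant, electron‑withdrawing, non‑participating phenol cap.

**Step 10**
Reactants: 12
Product: 13 3‑[(2E,6E,10E,14S)‑15‑bromo‑14‑hydroxy‑3,7,11,15‑tetramethylhexadeca‑2,6,10‑trienyl]‑4‑(pivaloyloxy)benzoic acid
Conditions: 48 % aq HBr (1.2 equiv), LiBr (5 equiv), THF, −20 °C, 15 min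
Reagents that add atoms: hydrogen bromide Br
Why: Acid‑mediated (borderline SN1) epoxide opening puts bromide on the tertiary C15 and leaves the C14–O bond, and hence its S configuration, intact; epoxide protonation is far faster than alkene protonation, and the minor regioisomer recycles to 12 with base.

**Step 11**
Reactants: 13
Product: 14 19‑membered (2E,6E,10E,14S)‑macrolactone (C14–O–C(=O)Ar; C14 bears CBrMe2; aryl OPiv)
Conditions: MNBA (1.5 equiv), DMAP (4 equiv, no Et3N), CH2Cl2, rt; 13 added by syringe pump over 12 h (final 1 mM)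
Reagents that add atoms: none
Why: Shiina macrolactonisation activates the unhindered benzoic acid under weakly basic conditions that do not re‑close the bromohydrin, and acylation on oxygen retains C14.

**Step 12 (key step)**
Reactants: 14
Product: 15 15‑membered macrolide (2R,6S,7S,14S,10E): cyclohexane C2–C7 with equatorial C6–Br, C7 methyl, C3 exocyclic methylene; C10=C11 intact; aryl OPiv
Conditions: constant‑current electrolysis (0.5 mA cm⁻², 2.1 F mol⁻¹), RVC anode | Pt‑wire cathode (quasi‑divided), 2,4,6‑collidinium bromide (1.05 equiv), 2,4,6‑collidine (2 equiv), n‑Bu4NPF6 (0.1 M), CH2Cl2/HFIP 4:1, 5 mM, −20 °C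
Reagents that add atoms: 2,4,6‑collidinium bromide Cc1cc(C)[nH+]c(C)c1.[Br-]
Why: Proposed new method: anodic oxidation of Br⁻ (about +1 V, well below alkene or arene oxidation) in the presence of collidine meters out a bulky Br(collidine)2⁺ carrier whose Br⁺ shuttles reversibly among the three alkenes while HFIP mutes Br⁻ as a nucleophile, so the product is decided by the fastest irreversible C–C closure, expected to be C2=C3 attacking C7 of the C6,C7‑bromonium because that chair leaves the rigid units (ester‑arene, E‑alkene) of the new 15‑ring separated by sp3 spacers, whereas the C10,C11‑bromonium/C6=C7 mode packs ester–arene–CH2–alkene contiguously; anti addition across E‑C6=C7 and the E‑C2=C3 chair place Br, C8 and C1 all equatorial (relative 2R*,6S*,7S*), the fold imposed by the outward CBrMe2 group at (14S) exposes the Si face of C6 (absolute sense), hindered collidine removes the most accessible C3‑methyl proton to give the exocyclic alkene, and collidinium is reduced to H2 at Pt so that neither acid nor base accumulates and the C–Br bonds see no cathodic potential; closest known reaction types are stoichiometric Br⁺ polyene and transannular bromocyclisations and bromide‑mediated anodic bromofunctionalisation of alkenes.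

**Step 13**
Reactants: 15
Product: 16 bromophycolide S O‑pivalate (2R,6S,7S,10S,11S,14S)
Conditions: mCPBA (1.05 equiv), NaHCO3, CH2Cl2, −20 → 0 °C
Reagents that add atoms: m‑chloroperoxybenzoic acid OOC(=O)c1cccc(Cl)c1
Why: Prilezhaev epoxidation favours the trisubstituted C10=C11 over the hindered 1,1‑disubstituted exocyclic alkene; syn addition to the E‑alkene gives the trans oxirane, and peripheral attack on the conformationally biased 15‑membered ring (C10 Si face) sets 10S,11S under control of the existing stereocentres.

**Step 14**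
Reactants: 16
Product: 17 bromophycolide S
Conditions: K2CO3 (1.5 equiv), MeOH/THF, 0 °C → rt; aq NH4Cl
Reagents that add atoms: none
Why: Methanolysis (transesterification) of the activated aryl pivalate (phenol pKa ≈ 8.4) is much faster than attack on the hindered secondary benzoate lactone, and the phenoxide then deactivates that lactone further; the epoxide and both bromides are inert to these conditions.

## Compound list
| No. | Name | SMILES | Role |
|---|---|---|---|
| 1 | methyl 4‑hydroxybenzoate | COC(=O)c1ccc(O)cc1 | starting material |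
| 2 | geranyl bromide | CC(C)=CCC/C(C)=C/CBr | starting material |
| 3 | methyl 3‑geranyl‑4‑hydroxybenzoate | COC(=O)c1ccc(O)c(C/C=C(\C)CCC=C(C)C)c1 | intermediate |
| 4 | (2E,6E)‑8‑oxogeranyl benzoate (enal) | COC(=O)c1ccc(O)c(C/C=C(\C)CC/C=C(\C)C=O)c1 | intermediate |
| 5 | (2E,6E)‑3,7‑dimethylnona‑2,6,8‑trienyl benzoate | COC(=O)c1ccc(O)c(C/C=C(\C)CC/C=C(\C)C=C)c1 | intermediate |
| 6 | ethyl (2S)‑5‑oxotetrahydrofuran‑2‑carboxylate | CCOC(=O)[C@@H]1CCC(=O)O1 | starting material |
| 7 | (5S)‑5‑(2‑hydroxypropan‑2‑yl)dihydrofuran‑2(3H)‑one | CC(C)(O)[C@@H]1CCC(=O)O1 | intermediate |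
| 8 | (3S)‑2‑methylhept‑6‑yne‑2,3‑diol | C#CCC[C@H](O)C(C)(C)O | intermediate |
| 9 | (3S,6E)‑7‑iodo‑2,6‑dimethylhept‑6‑ene‑2,3‑diol | I/C=C(\C)CC[C@H](O)C(C)(C)O | intermediate |
| 10 | (14S)‑14,15‑diol methyl ester | COC(=O)c1ccc(O)c(C/C=C(\C)CC/C=C(\C)CC/C=C(\C)CC[C@H](O)C(C)(C)O)c1 | intermediate |
| 11 | (14S)‑14,15‑epoxide methyl ester | COC(=O)c1ccc(O)c(C/C=C(\C)CC/C=C(\C)CC/C=C(\C)CC[C@@H]2OC2(C)C)c1 | intermediate |
| 12 | (14S)‑epoxy O‑pivaloyl acid | CC(C)(C)C(=O)Oc1ccc(C(=O)O)cc1C/C=C(\C)CC/C=C(\C)CC/C=C(\C)CC[C@@H]1OC1(C)C | intermediate |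
| 13 | (14S)‑14‑hydroxy‑15‑bromo seco‑acid | CC(C)(C)C(=O)Oc1ccc(C(=O)O)cc1C/C=C(\C)CC/C=C(\C)CC/C=C(\C)CC[C@H](O)C(C)(C)Br | intermediate |
| 14 | 19‑membered triene macrolactone | CC(C)(C)C(=O)Oc1ccc2cc1C/C=C(\C)CC/C=C(\C)CC/C=C(\C)CC[C@@H](C(C)(C)Br)OC2=O | intermediate |
| 15 | 10,11‑deoxy‑bromophycolide S O‑pivalate | C=C1CC[C@H](Br)[C@@]2(C)CC/C=C(\C)CC[C@@H](C(C)(C)Br)OC(=O)c3ccc(OC(=O)C(C)(C)C)c(c3)C[C@H]12 | intermediate |
| 16 | bromophycolide S O‑pivalate | C=C1CC[C@H](Br)[C@@]2(C)CC[C@@H]3O[C@@]3(C)CC[C@@H](C(C)(C)Br)OC(=O)c3ccc(OC(=O)C(C)(C)C)c(c3)C[C@H]12 | intermediate |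
| 17 | bromophycolide S | C=C1CC[C@H](Br)[C@@]2(C)CC[C@@H]3O[C@@]3(C)CC[C@@H](C(C)(C)Br)OC(=O)c3ccc(O)c(c3)C[C@H]12 | target |

## Step count
- **Total steps:** 14.
- **Longest linear sequence:** 11 (steps 1–3 then 7–14; the branch through steps 4–6 then 7–14 is equally long).

## Three steps most likely to fail
1. **Step 12 (new electrochemical transannular bromocyclisation).**
   - Risks: initiation at C10=C11, the wrong facial sense, endocyclic alkene isomers, and ionisation of C15–Br in HFIP.
   - Fallback (known chemistry, ring before macrocycle): hydroborate and oxidise 5 to the C9 alcohol, then silylate it and pivaloylate the phenol. Cyclise this two‑alkene substrate with a stoichiometric Br⁺ salt (BDSB, MeNO2), which removes the site problem. Convert C9–OH to the iodide and join it to 9 by sp3–sp2 Negishi or Suzuki coupling.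
   - The ring is then racemic, so the two diastereomers must be separated before steps 8–11. This costs about four steps and half of the west material.
2. **Step 11 (lactonisation of a hindered, base‑sensitive bromohydrin).**
   - Fallback: change the order of events. Saponify and pivaloylate diol 10 directly, then Shiina‑lactonise through the secondary C14‑OH (the tertiary OH is inert).
   - Dehydrate C15‑OH (Burgess) to the isopropenyl group, then install the tertiary bromide by cobalt‑catalysed HAT hydrobromination (silane/TsBr). This reaction is selective for the 1,1‑disubstituted alkene over the three trisubstituted ones.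
3. **Step 13 (facial selectivity of the macrocycle‑controlled epoxidation).**
   - Fallback: deliver oxygen to the opposite face through a halohydrin. NBS in aqueous THF gives the 10‑bromo‑11‑hydroxy compound, with Br⁺ on the exposed face and water attacking C11 anti.
   - K2CO3/MeOH then closes the oxirane with inversion at C10 and removes the pivalate in the same pot, so the step count is unchanged.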